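**Plan**
Numbering: chain from the vinyl end, C1=C2, ester carbinol C10, oxolane O–C11–C12–C13(OH)–C14, pentyl C15–C19.
Cuts, in retrosynthetic order: the myristate acyl–O bond at C10, C9–C10 (organomagnesium addition to a C10 aldehyde), C16=C17 (cross-metathesis, then saturation), and in the key step both O–C14 and C14–C15.
Enabling feature: C14 is the ring carbon bonded to the ring oxygen, to carbinol carbon C13 and to the pentyl chain, so with C13 as a ketone it can be a metal carbenoid that takes up the C11 ether oxygen and then an allyl group migrating from that oxygen.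
Forward: (R)-malate → acyclic allyl ether diazoketone (C10–C14) → the only ring (oxolan-3-one) closes in step 6 → C13 reduction → allyl extended to pentyl → C10 aldehyde → non-8-enyl Grignard → myristate → PMB removal.
Stereochemistry: C11 from dimethyl (R)-malate; C14 from C11 in the rearrangement (2,5-trans); C13 by hydride attack anti to the C14 substituent (2,3-cis); C10 by chelation-controlled addition (threo, R).
Key step: step 6

Remark: the catalyst-bound carbenoid 9 is drawn with one acac ligand on copper; the true ligand sphere of the active species is an assumption and does not affect the argument.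
Remark: 14 is expected as an E/Z mixture (drawn E); both isomers converge on 15 in step 9.

Step 1
Reactants: 1 dimethyl (R)-malate
Product: 2 methyl (3R)-3,4-dihydroxybutanoate
Conditions: BH3·SMe2 (1.0 equiv), NaBH4 (5 mol%), THF, 0 °C → rt; MeOH quench
Reagents that add atoms: none
Why: Hydroxyl-directed chemoselective borane reduction: the C11 hydroxyl forms an alkoxyborane that delivers hydride through a five-membered chelate to the adjacent ester only, so the distal ester and the stereocentre should stay untouched.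

Step 2
Reactants: 2 methyl (3R)-3,4-dihydroxybutanoate
Product: 3 methyl (3R)-4-[(tert-butyldiphenylsilyl)oxy]-3-hydroxybutanoate
Conditions: TBDPSCl, imidazole, CH2Cl2, 0 °C
Reagents that add atoms: tert-butyl(chloro)diphenylsilane, CC(C)(C)[Si](Cl)(c1ccccc1)c1ccccc1
Why: Selective silylation of a primary over a secondary hydroxyl with a bulky silyl chloride, which also removes the hydroxyl that could lactonise onto the ester.

Step 3
Reactants: 3 methyl (3R)-4-[(tert-butyldiphenylsilyl)oxy]-3-hydroxybutanoate, 4 allyl 2,2,2-trichloroacetimidate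
Product: 5 methyl (3R)-3-(allyloxy)-4-[(tert-butyldiphenylsilyl)oxy]butanoate
Conditions: TfOH (cat.), cyclohexane/CH2Cl2 (2:1), rt
Reagents that add atoms: none
Why: Acid-catalysed trichloroacetimidate O-alkylation transfers the allyl group under non-basic conditions, so the β-hydroxy ester should neither eliminate, undergo retro-aldol cleavage nor suffer silyl migration, and the C11–O bond is not broken.

Step 4
Reactants: 5 methyl (3R)-3-(allyloxy)-4-[(tert-butyldiphenylsilyl)oxy]butanoate
Product: 6 (3R)-3-(allyloxy)-4-[(tert-butyldiphenylsilyl)oxy]butanoic acid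
Conditions: LiOH·H2O, THF/H2O, 0 °C → rt; then 1 M HCl to pH 3
Reagents that add atoms: lithium hydroxide, [Li+].[OH-]
Why: Saponification of a methyl ester with LiOH at or below room temperature is expected to be faster than β-elimination of the allyloxy group and to leave the TBDPS ether intact.

Step 5
Reactants: 6 (3R)-3-(allyloxy)-4-[(tert-butyldiphenylsilyl)oxy]butanoic acid
Product: 8 (4R)-4-(allyloxy)-5-[(tert-butyldiphenylsilyl)oxy]-1-diazopentan-2-one, via isobutyl carbonic mixed anhydride 7 (not isolated)
Conditions: i-BuOCOCl, Et3N, Et2O, −20 → 0 °C; then CH2N2 (excess, ethereal solution), 0 °C → rt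
Reagents that add atoms: diazomethane, C=[N+]=[N-]
Why: Mixed-anhydride activation followed by C-acylation of diazomethane (the diazoketone stage of an Arndt–Eistert sequence) avoids an acid chloride and HCl, which the silyl and allyl ethers would tolerate less well.

Step 6
Reactants: 8 (4R)-4-(allyloxy)-5-[(tert-butyldiphenylsilyl)oxy]-1-diazopentan-2-one
Product: 11 (2S,5R)-2-allyl-5-{[(tert-butyldiphenylsilyl)oxy]methyl}oxolan-3-one, via (acac)Cu carbenoid 9 (not isolated), via allyloxonium ylide 10 (not isolated)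
Conditions: Cu(acac)2 (10 mol%), THF, reflux, slow addition of 8
Reagents that add atoms: none
Why: The catalyst formed from Cu(acac)2 (a divalent copper precatalyst) strips N2 from 8 to give the electrophilic carbenoid 9 at C14; a lone pair of the allyl ether oxygen on C11 adds to this carbon (O–C14) to give the five-membered allyloxonium ylide 10, free or still copper-bound, and a suprafacial [2,3]-sigmatropic shift then carries the allyl group from oxygen to C14 (C14–C15) and leaves the C13 ketone. The closest known reaction type is the copper-catalysed tandem oxonium ylide formation and [2,3]-rearrangement of 4-allyloxy-1-diazoalkan-2-ones, an established entry to 2,5-trans 2-allyloxolan-3-ones, so this is precedented chemistry on a new substrate. The oxolane (O, C11, C12, C13, C14) closes by O–C bond formation, the ether oxygen attacking the carbenoid carbon in a 5-exo sense with respect to the Cu=C bond. The new stereocentre C14 is controlled by C11: in the envelope-shaped transition state the O-allyl group lies on the ring face anti to the C11 silyloxymethyl group and is handed over on that same face, so the allyl group on C14 ends trans to the C11 substituent (2S,5R). The step needs ylide formation to win over C–H insertion at the C10 methylene next to the silyl ether oxygen, over [1,2]-shift and over carbene dimerisation, and it needs 2,5-trans selectivity; copper rather than Rh2(OAc)4 disfavours C–H insertion, the allyl group makes the symmetry-allowed [2,3] path fast, slow addition at reflux suppresses dimerisation, and the single C11 substituent biases the ylide face.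

Step 7
Reactants: 11 (2S,5R)-2-allyl-5-{[(tert-butyldiphenylsilyl)oxy]methyl}oxolan-3-one
Product: 12 (2S,3S,5R)-2-allyl-5-{[(tert-butyldiphenylsilyl)oxy]methyl}oxolan-3-ol
Conditions: LiBH(s-Bu)3, THF, −78 °C; then H2O
Reagents that add atoms: none
Why: Substrate-controlled reduction with a bulky hydride, which should approach C13 from the face opposite the adjacent C14 allyl group and so place the hydroxyl cis to it (13S), while also removing the epimerisable α-keto position.

Step 8
Reactants: 12 (2S,3S,5R)-2-allyl-5-{[(tert-butyldiphenylsilyl)oxy]methyl}oxolan-3-ol, 13 cis-hex-3-ene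
Product: 14 (2S,3S,5R)-5-{[(tert-butyldiphenylsilyl)oxy]methyl}-2-[(2E)-pent-2-en-1-yl]oxolan-3-ol
Conditions: second-generation Grubbs catalyst (H2IMes)(PCy3)Cl2Ru=CHPh (5 mol%), 13 (excess), CH2Cl2, 40 °C
Reagents that add atoms: none
Why: Olefin cross-metathesis of a terminal alkene with an excess of a symmetrical internal alkene exchanges the terminal methylene for a propylidene unit (C16=C17) with little homodimerisation, and free secondary alcohols and silyl ethers are tolerated.

Step 9
Reactants: 14 (2S,3S,5R)-5-{[(tert-butyldiphenylsilyl)oxy]methyl}-2-[(2E)-pent-2-en-1-yl]oxolan-3-ol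
Product: 15 (2S,3S,5R)-5-{[(tert-butyldiphenylsilyl)oxy]methyl}-2-pentyloxolan-3-ol
Conditions: H2 (1 atm), Pd/C, EtOAc, rt
Reagents that add atoms: none
Why: Catalytic hydrogenation saturates the disubstituted alkene of either geometry; it is placed before the PMB group is introduced and no benzylic or allylic C–O bond is present.

Step 10
Reactants: 15 (2S,3S,5R)-5-{[(tert-butyldiphenylsilyl)oxy]methyl}-2-pentyloxolan-3-ol
Product: 16 tert-butyl{[(2R,4S,5S)-4-[(4-methoxybenzyl)oxy]-5-pentyloxolan-2-yl]methoxy}diphenylsilane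
Conditions: NaH, PMBCl, Bu4NI (cat.), DMF, 0 °C → rt
Reagents that add atoms: 4-methoxybenzyl chloride, COc1ccc(CCl)cc1
Why: Williamson etherification of the C13 alkoxide; the silyl ether sits on the opposite ring face, so silyl migration is not expected, and the PMB group can later be removed without touching an ester or a terminal alkene.

Step 11
Reactants: 16 tert-butyl{[(2R,4S,5S)-4-[(4-methoxybenzyl)oxy]-5-pentyloxolan-2-yl]methoxy}diphenylsilane
Product: 17 [(2R,4S,5S)-4-[(4-methoxybenzyl)oxy]-5-pentyloxolan-2-yl]methanol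
Conditions: TBAF, THF, 0 °C → rt
Reagents that add atoms: none
Why: Fluoride-mediated desilylation is orthogonal to the PMB ether and frees only the C10 hydroxyl.

Step 12
Reactants: 17 [(2R,4S,5S)-4-[(4-methoxybenzyl)oxy]-5-pentyloxolan-2-yl]methanol
Product: 18 (2R,4S,5S)-4-[(4-methoxybenzyl)oxy]-5-pentyloxolane-2-carbaldehyde
Conditions: DMP, CH2Cl2, 0 °C → rt; used without storage
Reagents that add atoms: none
Why: Dess–Martin oxidation gives the α-alkoxy aldehyde under near-neutral, non-epimerising conditions, so the C11 configuration should be retained if the aldehyde is used at once.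

Step 13
Reactants: 18 (2R,4S,5S)-4-[(4-methoxybenzyl)oxy]-5-pentyloxolane-2-carbaldehyde, 19 9-bromonon-1-ene
Product: 21 (1R)-1-[(2R,4S,5S)-4-[(4-methoxybenzyl)oxy]-5-pentyloxolan-2-yl]dec-9-en-1-ol, via non-8-enylmagnesium bromide 20 (not isolated)
Conditions: 19, Mg, Et2O, rt (gives 20); 18, MgBr2·OEt2, CH2Cl2, −78 °C, then 20; aq. NH4Cl
Reagents that add atoms: none
Why: Grignard addition under Cram chelation control: magnesium bridges the aldehyde oxygen and the ring oxygen in a five-membered chelate, and the nucleophile should attack the carbonyl face on the side of the C11 hydrogen, which gives the threo (10R,11R) carbinol.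

Step 14
Reactants: 21 (1R)-1-[(2R,4S,5S)-4-[(4-methoxybenzyl)oxy]-5-pentyloxolan-2-yl]dec-9-en-1-ol, 22 tetradecanoyl chloride
Product: 23 (1R)-1-[(2R,4S,5S)-4-[(4-methoxybenzyl)oxy]-5-pentyloxolan-2-yl]dec-9-en-1-yl tetradecanoate
Conditions: pyridine, DMAP (cat.), CH2Cl2, 0 °C → rt
Reagents that add atoms: none
Why: DMAP-catalysed acylation of the only free hydroxyl with an acid chloride proceeds with retention at C10, since the C10–O bond is not broken.

Step 15
Reactants: 23 (1R)-1-[(2R,4S,5S)-4-[(4-methoxybenzyl)oxy]-5-pentyloxolan-2-yl]dec-9-en-1-yl tetradecanoate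
Product: 24 (1R)-1-[(2R,4S,5S)-4-hydroxy-5-pentyloxolan-2-yl]dec-9-en-1-yl tetradecanoate
Conditions: DDQ, CH2Cl2/pH 7 phosphate buffer (10:1), 0 °C → rt
Reagents that add atoms: none
Why: Oxidative PMB ether cleavage with DDQ is neutral and should leave the ester and the terminal alkene alone; acyl migration from O10 to O13 would need a seven-membered transition state across the trans-substituted ring and is not expected.

**Compound list**
1 | dimethyl (R)-malate | COC(=O)C[C@@H](O)C(=O)OC | starting material
2 | methyl (3R)-3,4-dihydroxybutanoate | OC[C@H](O)CC(=O)OC | intermediate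
3 | methyl (3R)-4-[(tert-butyldiphenylsilyl)oxy]-3-hydroxybutanoate | CC(C)(C)[Si](c1ccccc1)(c1ccccc1)OC[C@H](O)CC(=O)OC | intermediate
4 | allyl 2,2,2-trichloroacetimidate | C=CCOC(=N)C(Cl)(Cl)Cl | starting material
5 | methyl (3R)-3-(allyloxy)-4-[(tert-butyldiphenylsilyl)oxy]butanoate | CC(C)(C)[Si](c1ccccc1)(c1ccccc1)OC[C@H](OCC=C)CC(=O)OC | intermediate
6 | (3R)-3-(allyloxy)-4-[(tert-butyldiphenylsilyl)oxy]butanoic acid | CC(C)(C)[Si](c1ccccc1)(c1ccccc1)OC[C@H](OCC=C)CC(=O)O | intermediate
7 | (3R)-3-(allyloxy)-4-[(tert-butyldiphenylsilyl)oxy]butanoic isobutyl carbonic anhydride | CC(C)(C)[Si](c1ccccc1)(c1ccccc1)OC[C@H](OCC=C)CC(=O)OC(=O)OCC(C)C | intermediate (not isolated)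
8 | (4R)-4-(allyloxy)-5-[(tert-butyldiphenylsilyl)oxy]-1-diazopentan-2-one | CC(C)(C)[Si](c1ccccc1)(c1ccccc1)OC[C@H](OCC=C)CC(=O)C=[N+]=[N-] | intermediate
9 | copper carbenoid of 8, drawn as (acac)Cu=CH–C(=O)–CH2–CH(OCH2CH=CH2)–CH2OTBDPS, (4R) | CC(C)(C)[Si](c1ccccc1)(c1ccccc1)OC[C@H](OCC=C)CC(=O)C=[Cu]OC(C)=CC(C)=O | intermediate (not isolated)
10 | (5R)-1-allyl-5-{[(tert-butyldiphenylsilyl)oxy]methyl}-3-oxooxolan-1-ium-2-ide (cyclic allyloxonium ylide) | CC(C)(C)[Si](c1ccccc1)(c1ccccc1)OC[C@H]1CC(=O)[CH-][O+]1CC=C | intermediate (not isolated)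
11 | (2S,5R)-2-allyl-5-{[(tert-butyldiphenylsilyl)oxy]methyl}oxolan-3-one | CC(C)(C)[Si](c1ccccc1)(c1ccccc1)OC[C@H]1CC(=O)[C@H](CC=C)O1 | intermediate
12 | (2S,3S,5R)-2-allyl-5-{[(tert-butyldiphenylsilyl)oxy]methyl}oxolan-3-ol | CC(C)(C)[Si](c1ccccc1)(c1ccccc1)OC[C@H]1C[C@H](O)[C@H](CC=C)O1 | intermediate
13 | cis-hex-3-ene | CC/C=C\CC | starting material
14 | (2S,3S,5R)-5-{[(tert-butyldiphenylsilyl)oxy]methyl}-2-[(2E)-pent-2-en-1-yl]oxolan-3-ol | CC(C)(C)[Si](c1ccccc1)(c1ccccc1)OC[C@H]1C[C@H](O)[C@H](C/C=C/CC)O1 | intermediate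
15 | (2S,3S,5R)-5-{[(tert-butyldiphenylsilyl)oxy]methyl}-2-pentyloxolan-3-ol | CC(C)(C)[Si](c1ccccc1)(c1ccccc1)OC[C@H]1C[C@H](O)[C@H](CCCCC)O1 | intermediate
16 | tert-butyl{[(2R,4S,5S)-4-[(4-methoxybenzyl)oxy]-5-pentyloxolan-2-yl]methoxy}diphenylsilane | CC(C)(C)[Si](c1ccccc1)(c1ccccc1)OC[C@H]1C[C@H](OCc2ccc(OC)cc2)[C@H](CCCCC)O1 | intermediate
17 | [(2R,4S,5S)-4-[(4-methoxybenzyl)oxy]-5-pentyloxolan-2-yl]methanol | OC[C@H]1C[C@H](OCc2ccc(OC)cc2)[C@H](CCCCC)O1 | intermediate
18 | (2R,4S,5S)-4-[(4-methoxybenzyl)oxy]-5-pentyloxolane-2-carbaldehyde | O=C[C@H]1C[C@H](OCc2ccc(OC)cc2)[C@H](CCCCC)O1 | intermediate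
19 | 9-bromonon-1-ene | C=CCCCCCCCBr | starting material
20 | non-8-enylmagnesium bromide | C=CCCCCCCC[Mg]Br | intermediate (not isolated)
21 | (1R)-1-[(2R,4S,5S)-4-[(4-methoxybenzyl)oxy]-5-pentyloxolan-2-yl]dec-9-en-1-ol | C=CCCCCCCC[C@@H](O)[C@H]1C[C@H](OCc2ccc(OC)cc2)[C@H](CCCCC)O1 | intermediate
22 | tetradecanoyl chloride | CCCCCCCCCCCCCC(=O)Cl | starting material
23 | (1R)-1-[(2R,4S,5S)-4-[(4-methoxybenzyl)oxy]-5-pentyloxolan-2-yl]dec-9-en-1-yl tetradecanoate | C=CCCCCCCC[C@@H](OC(=O)CCCCCCCCCCCCC)[C@H]1C[C@H](OCc2ccc(OC)cc2)[C@H](CCCCC)O1 | intermediate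
24 | (1R)-1-[(2R,4S,5S)-4-hydroxy-5-pentyloxolan-2-yl]dec-9-en-1-yl tetradecanoate | C=CCCCCCCC[C@@H](OC(=O)CCCCCCCCCCCCC)[C@H]1C[C@H](O)[C@H](CCCCC)O1 | target

Total step count: 15. Longest linear sequence: 15 steps (1 → 24); compounds 4, 13, 19 and 22 are used as purchased.

**Steps most likely to fail**

Step 6. The carbenoid may be diverted before or after ylide formation: C–H insertion at the C10 methylene, [1,2]-shift, dimerisation, or insufficient 2,5-trans selectivity in the allyl transfer. The fallback keeps the same two bond formations but generates the carbenoid from an alkyne instead of a diazoketone; it sets out from 5 and returns at 11. Reduction of 5 with i-Bu2AlH at −78 °C should give (3R)-3-(allyloxy)-4-[(tert-butyldiphenylsilyl)oxy]butanal F1. Ohira–Bestmann homologation (dimethyl (1-diazo-2-oxopropyl)phosphonate, K2CO3, MeOH) should then give tert-butyl{[(2R)-2-(allyloxy)pent-4-yn-1-yl]oxy}diphenylsilane F2. Gold-catalysed oxidation of the terminal alkyne (Ph3PAuNTf2, 8-methylquinoline N-oxide, 1,2-dichloroethane, rt) is expected to place the oxygen on C13 and the gold carbenoid on C14, which should pass through the same kind of oxonium ylide and [2,3]-shift to 11.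

Step 13. Facial selectivity in the addition may be poor if open (Felkin–Anh) and chelated transition states compete. The fallback sets C10 by reduction instead of addition; it sets out from 18 and returns at 21. Addition of 20 to 18 is run without regard to selectivity, and the epimer (1S)-1-[(2R,4S,5S)-4-[(4-methoxybenzyl)oxy]-5-pentyloxolan-2-yl]dec-9-en-1-ol F3 formed beside 21 is not separated. The mixture is oxidised with DMP to the ketone 1-[(2R,4S,5S)-4-[(4-methoxybenzyl)oxy]-5-pentyloxolan-2-yl]dec-9-en-1-one F4. Reduction with LiBH(s-Bu)3 at −78 °C, a non-chelating hydride that follows the Felkin–Anh model with the ring oxygen anti to the incoming hydride, should then give the threo alcohol 21.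

Step 7. Hydride delivery may occur partly from the face syn to the allyl group, because the anti face carries the 1,3-related C11 substituent. The fallback sets C13 by inversion; it sets out from 11 and returns at 12. Whatever reduction of 11 is used (for example NaBH4 in MeOH), the wrong epimer (2S,3R,5R)-2-allyl-5-{[(tert-butyldiphenylsilyl)oxy]methyl}oxolan-3-ol F5 is separated. Mitsunobu reaction (4-nitrobenzoic acid, PPh3, DIAD, THF) should convert it with inversion into (2S,3S,5R)-2-allyl-5-{[(tert-butyldiphenylsilyl)oxy]methyl}oxolan-3-yl 4-nitrobenzoate F6. Methanolysis (K2CO3, MeOH) then gives 12.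

**Further compounds**
F1 | step 6 | (3R)-3-(allyloxy)-4-[(tert-butyldiphenylsilyl)oxy]butanal | CC(C)(C)[Si](c1ccccc1)(c1ccccc1)OC[C@H](OCC=C)CC=O
F2 | step 6 | tert-butyl{[(2R)-2-(allyloxy)pent-4-yn-1-yl]oxy}diphenylsilane | CC(C)(C)[Si](c1ccccc1)(c1ccccc1)OC[C@H](OCC=C)CC#C
F3 | step 13 | (1S)-1-[(2R,4S,5S)-4-[(4-methoxybenzyl)oxy]-5-pentyloxolan-2-yl]dec-9-en-1-ol | C=CCCCCCCC[C@H](O)[C@H]1C[C@H](OCc2ccc(OC)cc2)[C@H](CCCCC)O1
F4 | step 13 | 1-[(2R,4S,5S)-4-[(4-methoxybenzyl)oxy]-5-pentyloxolan-2-yl]dec-9-en-1-one | C=CCCCCCCCC(=O)[C@H]1C[C@H](OCc2ccc(OC)cc2)[C@H](CCCCC)O1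
F5 | step 7 | (2S,3R,5R)-2-allyl-5-{[(tert-butyldiphenylsilyl)oxy]methyl}oxolan-3-ol | CC(C)(C)[Si](c1ccccc1)(c1ccccc1)OC[C@H]1C[C@@H](O)[C@H](CC=C)O1
F6 | step 7 | (2S,3S,5R)-2-allyl-5-{[(tert-butyldiphenylsilyl)oxy]methyl}oxolan-3-yl 4-nitrobenzoate | CC(C)(C)[Si](c1ccccc1)(c1ccccc1)OC[C@H]1C[C@H](OC(=O)c2ccc(cc2)[N+](=O)[O-])[C@H](CC=C)O1
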